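## Structural features

The target is a linear trimer of three C6–C3 units: three benzene rings (A, B and C), each with one methoxy and one allyl group, joined only by two diaryl ether oxygens. Ring A is a 4-allyl-2-methoxyphenyl group whose C1 carries the first ether oxygen. Ring B is the centre: that oxygen sits on C6, the second ether oxygen on C1, methoxy on C2 and allyl on C4. Ring C is attached through C1, has the only free hydroxyl on C2, methoxy on C3 and allyl on C5. There is no stereocentre and no ring beyond the three arenes, so nothing has to be controlled in three dimensions. The fragile elements are the three allyl groups (migration into conjugation under strong base or metal hydrides, epoxidation by electrophilic oxidants) and the oxidisable guaiacol-type phenol of ring C. The real difficulty is regiochemical and steric: ring B carries three contiguous oxygens, its central oxygen on C1 is flanked on both sides, and three nearly identical electron-rich arenes must be joined in a fixed order with one hydroxyl left free. The key step exploits ring A, where the ether carbon C1 is para to the allyl-bearing C4 and ortho to the C2 methoxy group. If the allyl CH2 is carried as a formyl carbon, C1 becomes an activated C–F position and the ring A–O bond can be made by SNAr from the ring B phenol (oxygen on C6).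

## Logic of the disconnections

13 back to 12: the bond cut is the O–CH2 bond of the acetal on the ring C oxygen. It is cut last because a masked ring C hydroxyl is what lets exactly one phenol react in each C–O bond formation. The skeleton is not simplified, but the order of ring assembly becomes controllable. The forward demand is an acid mild enough to leave three allyl groups and two diaryl ethers alone.

12 back to 9 (through 11 and 10): the bond cut is the CH2–CH bond inside the ring A allyl group, and the remaining benzylic carbon is traced back through bromide 11 and alcohol 10 to the formyl group of 9. This converts the ring A substituent at C4 into an acceptor para to the ether carbon. The gain is that ring A becomes a bought building block. The forward demand is a vinyl transfer to a benzylic bromide that does not move any double bond into conjugation.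

9 back to 7 and 8: the bond cut is C1(ring A)–O. Cutting here removes a whole ring in one metal-free step and uses the formyl group twice, as activator and as latent allyl carbon. The forward demand is a single free phenol in 7 and a base too weak to isomerise the allyl groups.

7 back to 5 (through 6): the C6–O bond of the ring B hydroxyl is traced to the C6–CHO bond of 5 by aryl migration to oxygen. The formyl group marks the position of this hydroxyl unambiguously and arrives with the bought ring B unit. The forward demand is an oxidant that inserts oxygen at the aldehyde faster than it attacks two terminal alkenes.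

5 back to 3 and 4: the bond cut is C1(ring C)–O, the central and most hindered ether. It separates the dimer into two monocyclic units of equal size, one of them bought. The forward demand is a copper-mediated coupling that tolerates ortho substituents on both partners.

3 back to 1 (through 2): the bonds cut are the acetal O–CH2 bond and the ring C–Br bond. The bromine goes onto the only free position ortho to the hydroxyl of 1, so the whole ring C unit comes from a bulk natural phenol. The forward demand is ring bromination without attack on the allyl double bond.

## Other disconnections considered

Alternative 1: Ring B is assembled instead of bought; the cuts are the C3–C4 and C5–C6 bonds of ring B. In the forward direction the chlorocyclobutenone A1 (racemic at the chlorine-bearing carbon) already carries the ring C aryloxy group and the methoxy group on its double bond. It would be coupled with the dienylstannane A2 under zerovalent palladium catalysis. The resulting 4-alkenylcyclobutenone would open thermally to a dienylketene and reclose by 6π-electrocyclisation to phenol A3, which is the same compound as 7.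
- In its favour: every oxygen of ring B is in place before the arene exists. The congested central ether would be made by addition–elimination of phenol A4 on dimethyl squarate A5, which is indifferent to the ortho substituents that burden step 3. On this point the alternative is the better plan, and it also exposes the allyl groups to no oxidant.
- Against it: A4 (outer hydroxyl free, inner one protected) needs several steps of its own. A1 requires selective reduction of the carbonyl next to the methoxy-bearing carbon, then chlorination, and such chlorocyclobutenones are labile. A2 must be prepared as well.
- Comparison: on structure both plans reach the identical phenol with unambiguous regiochemistry (equal). On mechanism the pericyclic cascade is cleaner than the copper coupling plus peracid pair. On step economy it is clearly longer, roughly eight or nine operations to A3 against four to 7.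

Alternative 2: The cut is the C4–CH2 bond of the ring B allyl group, made at the stage of a ring A–ring B dimer. In the forward direction the O-allyl ether A6 would be heated. Both positions ortho to its allyloxy oxygen are occupied, so two successive [3,3] shifts carry the allyl group to C4 and give phenol A7.
- In its favour: no reagent is needed, the regiochemistry is forced, and the rearrangement unmasks the hydroxyl for the next etherification, so allyl serves as its own protecting group.
- Against it: the last C–O bond would be the central one, made by copper coupling of A7, a phenol flanked by aryloxy and methoxy, with an ortho-alkoxy aryl bromide such as 3. The most hindered bond would thus be formed latest, on the most valuable intermediate. It cannot be replaced by SNAr, because ring C has no acceptor position ortho or para to its ether carbon. Heating near 190 °C also risks side reactions of the ortho-dienone intermediates.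
- Comparison: on structure it delivers the same ring B pattern with equal certainty. On mechanism the hindered copper coupling is of the same class as step 3 (equal in kind, worse in timing). On step economy it is the better plan on paper: coupling of A7 with 3 would give 12 directly, about seven steps to 13 against nine. The chosen plan accepts two more steps to place the hindered coupling early and to finish the ether framework with a metal-free substitution.

Alternative 3: The cut is the C1(ring B)–O bond, with ring B at the oxidation level of a cyclohexane-1,3-dione. In the forward direction Rh2(OAc)4 would decompose the diazo dione A8 in the presence of phenol A4. The divalent-rhodium carbenoid would insert into the O–H bond and give the 2-aryloxy dione A9 (enol form, racemic at the allyl-bearing carbon, which is of no consequence). Mono-O-methylation and dehydrogenation would then lead to A3.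
- In its favour: the most hindered ether is formed at a carbenoid carbon at room temperature with a catalytic metal, with no steric penalty. On this point it is better than step 3. The two carbonyls of A9 are equivalent, so the methylation is unambiguous (equal to the chosen plan in regiochemical certainty).
- Against it: the acceptor-substituted carbenoid can also cyclopropanate or add across the terminal alkenes of A4 and A8. The aromatisation of A9 needs dehydrogenating or halogenating reagents that threaten the allyl groups. A8 and A4 both require multistep preparation.
- Comparison: on structure it reaches the same phenol. On mechanism it trades a hindered Ullmann coupling for a chemoselectivity problem and a redox adjustment. On step economy it is the longest of the four plans.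

Key step: step 5

Assumption: 1 (eugenol) and 4 (5-allyl-2-hydroxy-3-methoxybenzaldehyde) are taken as catalogue compounds; the target is achiral, so no stereochemical assumption is needed.

## Route

Step 1
Reactants: 1 eugenol (4-allyl-2-methoxyphenol)
Product: 2 4-allyl-2-bromo-6-methoxyphenol
Conditions: NBS (1.0 equiv, in portions), i-Pr2NH (0.1 equiv), CH2Cl2, 0 °C, dark
Reagents that add atoms: N-bromosuccinimide, O=C1CCC(=O)N1Br
Why: Amine-catalysed electrophilic ortho-bromination of a phenol; the para position is blocked by the allyl group, so the hydroxyl directs bromine to the only free ortho carbon, and the activated ring should react much faster than the monosubstituted alkene.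

Step 2
Reactants: 2 4-allyl-2-bromo-6-methoxyphenol
Product: 3 5-allyl-1-bromo-3-methoxy-2-(methoxymethoxy)benzene
Conditions: NaH, THF, 0 °C; then MOMCl, 0 °C → rt
Reagents that add atoms: chloromethyl methyl ether, COCCl
Why: Williamson-type O-alkylation of the sodium phenoxide gives the MOM acetal, which is stable to the basic, reductive and organometallic steps that follow and is small enough not to block the neighbouring C–Br bond.

Step 3
Reactants: 3 5-allyl-1-bromo-3-methoxy-2-(methoxymethoxy)benzene; 4 5-allyl-2-hydroxy-3-methoxybenzaldehyde
Product: 5 5-allyl-2-[5-allyl-3-methoxy-2-(methoxymethoxy)phenoxy]-3-methoxybenzaldehyde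
Conditions: CuI (10 mol%), picolinic acid (20 mol%), K3PO4 (2 equiv), DMSO, 90 °C, Ar
Reagents that add atoms: none
Why: Ullmann-type copper-catalysed diaryl ether synthesis forms the central C1(ring C)–O bond; the picolinate ligand system is suited to ortho-substituted phenols and aryl bromides, and the formyl group ortho to the new ether fixes the position of the future ring B hydroxyl.

Step 4
Reactants: 5 5-allyl-2-[5-allyl-3-methoxy-2-(methoxymethoxy)phenoxy]-3-methoxybenzaldehyde
Product: 7 5-allyl-2-[5-allyl-3-methoxy-2-(methoxymethoxy)phenoxy]-3-methoxyphenol, via aryl formate 6 (not isolated)
Conditions: mCPBA (1.1 equiv), CH2Cl2, 0 °C → rt; aqueous NaHCO3/Na2S2O3 wash, evaporation; then K2CO3 (cat.), MeOH, rt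
Reagents that add atoms: 3-chloroperoxybenzoic acid, OOC(=O)c1cccc(Cl)c1
Why: Baeyer–Villiger (Dakin-type) oxidation, in which the ortho-aryloxy group makes the aryl group migrate to oxygen, followed by methanolysis of the formate; the electron-rich aldehyde should consume one equivalent of peracid well before the monosubstituted alkenes are epoxidised, and the MOM acetal is inert to the weak carboxylic acid.

Step 5
Reactants: 7 5-allyl-2-[5-allyl-3-methoxy-2-(methoxymethoxy)phenoxy]-3-methoxyphenol; 8 4-fluoro-3-methoxybenzaldehyde
Product: 9 4-{5-allyl-2-[5-allyl-3-methoxy-2-(methoxymethoxy)phenoxy]-3-methoxyphenoxy}-3-methoxybenzaldehyde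
Conditions: K2CO3 (2 equiv), 8 (1.3 equiv), DMSO, 100 °C, Ar
Reagents that add atoms: none
Why: K2CO3 converts 7 into its potassium phenoxide, which adds to C4 of 8 to give a Meisenheimer anion whose charge is delocalised into the para-formyl group; loss of fluoride restores aromaticity and forms the C1(ring A)–O bond. The closest known reaction type is the SNAr diaryl ether synthesis from phenoxides and 4-fluorobenzaldehydes in dipolar aprotic solvents. No ring is closed and no stereocentre is created, so only chemo- and site-selectivity are required. Single O-arylation is secured because 7 has exactly one free hydroxyl (the ring C oxygen is a MOM acetal) and 8 has exactly one activated C–F bond. The ortho-methoxy group of 8 slows the addition, but fluoride para to formyl should remain reactive enough in DMSO, and an excess of 8 is harmless because it has no enolisable hydrogen. Carbonate is far too weak to deprotonate the CH2 of the allyl groups and no metal is present, so the double bonds should stay out of conjugation. The formyl carbon that activates the substitution sits exactly where ring A needs the benzylic carbon of its allyl group.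

Step 6
Reactants: 9 4-{5-allyl-2-[5-allyl-3-methoxy-2-(methoxymethoxy)phenoxy]-3-methoxyphenoxy}-3-methoxybenzaldehyde
Product: 10 (4-{5-allyl-2-[5-allyl-3-methoxy-2-(methoxymethoxy)phenoxy]-3-methoxyphenoxy}-3-methoxyphenyl)methanol
Conditions: NaBH4, MeOH–THF, 0 °C
Reagents that add atoms: none
Why: Borohydride reduction of an aryl aldehyde to the benzylic alcohol; isolated alkenes, aryl ethers and the MOM acetal are inert to this hydride.

Step 7
Reactants: 10 (4-{5-allyl-2-[5-allyl-3-methoxy-2-(methoxymethoxy)phenoxy]-3-methoxyphenoxy}-3-methoxyphenyl)methanol
Product: 11 5-allyl-1-[4-(bromomethyl)-2-methoxyphenoxy]-2-[5-allyl-3-methoxy-2-(methoxymethoxy)phenoxy]-3-methoxybenzene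
Conditions: CBr4, PPh3, CH2Cl2, 0 °C; used directly after filtration through a short silica pad
Reagents that add atoms: carbon tetrabromide, BrC(Br)(Br)Br
Why: Appel bromination through an alkoxyphosphonium bromide and SN2 displacement at the primary benzylic carbon; the near-neutral conditions should spare the MOM acetal and the alkenes.

Step 8
Reactants: 11 5-allyl-1-[4-(bromomethyl)-2-methoxyphenoxy]-2-[5-allyl-3-methoxy-2-(methoxymethoxy)phenoxy]-3-methoxybenzene
Product: 12 5-allyl-1-(4-allyl-2-methoxyphenoxy)-2-[5-allyl-3-methoxy-2-(methoxymethoxy)phenoxy]-3-methoxybenzene
Conditions: Bu3SnCH=CH2 (1.2 equiv), Pd(PPh3)4 (5 mol%), toluene, 90 °C, Ar; aqueous KF work-up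
Reagents that add atoms: tributyl(vinyl)stannane, C=C[Sn](CCCC)(CCCC)CCCC
Why: Stille coupling of a benzylic bromide with a vinylstannane (oxidative addition to zerovalent palladium, transmetalation, reductive elimination) forms the CH2–CH bond of the ring A allyl group under neutral conditions without base.

Step 9
Reactants: 12 5-allyl-1-(4-allyl-2-methoxyphenoxy)-2-[5-allyl-3-methoxy-2-(methoxymethoxy)phenoxy]-3-methoxybenzene
Product: 13 4-allyl-2-[4-allyl-2-(4-allyl-2-methoxyphenoxy)-6-methoxyphenoxy]-6-methoxyphenol
Conditions: HCl (cat., conc.), MeOH–THF, 40 °C
Reagents that add atoms: none
Why: Acid-catalysed acetal exchange removes the MOM group through an oxocarbenium ion trapped by methanol; aryl methyl ethers, diaryl ethers and non-conjugated allyl groups are stable to dilute acid at this temperature.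

## Compound list

1 | eugenol (4-allyl-2-methoxyphenol) | C=CCc1ccc(O)c(OC)c1 | starting material
2 | 4-allyl-2-bromo-6-methoxyphenol | C=CCc1cc(Br)c(O)c(OC)c1 | intermediate
3 | 5-allyl-1-bromo-3-methoxy-2-(methoxymethoxy)benzene | C=CCc1cc(Br)c(OCOC)c(OC)c1 | intermediate
4 | 5-allyl-2-hydroxy-3-methoxybenzaldehyde | C=CCc1cc(C=O)c(O)c(OC)c1 | starting material
5 | 5-allyl-2-[5-allyl-3-methoxy-2-(methoxymethoxy)phenoxy]-3-methoxybenzaldehyde | C=CCc1cc(C=O)c(Oc2cc(CC=C)cc(OC)c2OCOC)c(OC)c1 | intermediate
6 | 5-allyl-2-[5-allyl-3-methoxy-2-(methoxymethoxy)phenoxy]-3-methoxyphenyl formate (aryl formate, not isolated) | C=CCc1cc(OC=O)c(Oc2cc(CC=C)cc(OC)c2OCOC)c(OC)c1 | intermediate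
7 | 5-allyl-2-[5-allyl-3-methoxy-2-(methoxymethoxy)phenoxy]-3-methoxyphenol | C=CCc1cc(O)c(Oc2cc(CC=C)cc(OC)c2OCOC)c(OC)c1 | intermediate
8 | 4-fluoro-3-methoxybenzaldehyde | COc1cc(C=O)ccc1F | starting material
9 | 4-{5-allyl-2-[5-allyl-3-methoxy-2-(methoxymethoxy)phenoxy]-3-methoxyphenoxy}-3-methoxybenzaldehyde | O=Cc1ccc(Oc2cc(CC=C)cc(OC)c2Oc2cc(CC=C)cc(OC)c2OCOC)c(OC)c1 | intermediate
10 | (4-{5-allyl-2-[5-allyl-3-methoxy-2-(methoxymethoxy)phenoxy]-3-methoxyphenoxy}-3-methoxyphenyl)methanol | OCc1ccc(Oc2cc(CC=C)cc(OC)c2Oc2cc(CC=C)cc(OC)c2OCOC)c(OC)c1 | intermediate
11 | 5-allyl-1-[4-(bromomethyl)-2-methoxyphenoxy]-2-[5-allyl-3-methoxy-2-(methoxymethoxy)phenoxy]-3-methoxybenzene | BrCc1ccc(Oc2cc(CC=C)cc(OC)c2Oc2cc(CC=C)cc(OC)c2OCOC)c(OC)c1 | intermediate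
12 | 5-allyl-1-(4-allyl-2-methoxyphenoxy)-2-[5-allyl-3-methoxy-2-(methoxymethoxy)phenoxy]-3-methoxybenzene | C=CCc1ccc(Oc2cc(CC=C)cc(OC)c2Oc2cc(CC=C)cc(OC)c2OCOC)c(OC)c1 | intermediate
13 | 4-allyl-2-[4-allyl-2-(4-allyl-2-methoxyphenoxy)-6-methoxyphenoxy]-6-methoxyphenol | C=CCc1ccc(Oc2cc(CC=C)cc(OC)c2Oc2cc(CC=C)cc(OC)c2O)c(OC)c1 | target

## Step count and least certain steps

Total step count: 9. Longest linear sequence: 9 steps (1 → 2 → 3 → 5 → 7 → 9 → 10 → 11 → 12 → 13); 4 and 8 enter as bought components.

Key step (step 5): the most likely failure is incomplete substitution. The C–F bond is activated by a single para-formyl group and shielded by the ortho-methoxy group, and raising the temperature invites migration of the allyl double bonds into conjugation and base-induced degradation of the aldehyde. The fallback replaces the addition–elimination by a copper-catalysed C–O coupling. It sets out from 7, which would be coupled with 4-bromo-3-methoxybenzaldehyde F1 (CuI, picolinic acid, K3PO4, DMSO, 90 °C), and it comes back to the route at 9.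

Copper coupling (step 3): the most likely failure is stalling of the catalytic cycle. The phenoxide of 4 is doubly ortho-substituted, electron-poor and able to chelate copper through its formyl group, so C–O bond formation may be slower than protodebromination of 3. The fallback is an oxidative Chan–Lam coupling at room temperature. It sets out from 3, which would be converted by bromine–lithium exchange (n-BuLi, THF, −78 °C), trapping with B(Oi-Pr)3 and mild aqueous work-up into [5-allyl-3-methoxy-2-(methoxymethoxy)phenyl]boronic acid F2. F2 would then be coupled with 4 (Cu(OAc)2, pyridine, 4 Å molecular sieves, CH2Cl2, air), and the route is rejoined at 5.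

Oxidation (step 4): the most likely failures are competing epoxidation of the two terminal alkenes and partial hydride migration leading to the carboxylic acid, because the migrating ring is activated only by one ortho-aryloxy group. The fallback abandons the formyl group as latent hydroxyl and uses a bromine atom, which can be exchanged for oxygen under alkaline, alkene-safe conditions. It sets out from 1 and 2 and comes back at 7:
- 1 would be iodinated ortho to the hydroxyl (NIS, cat. CF3CO2H, MeCN, 0 °C) to 4-allyl-2-iodo-6-methoxyphenol F3.
- F3 would be protected (NaH, MOMCl, THF) as 5-allyl-1-iodo-3-methoxy-2-(methoxymethoxy)benzene F4.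
- F4 would be coupled with bromophenol 2 (CuI, picolinic acid, K3PO4, DMSO, 80 °C), where the aryl iodide should react in preference to the bromide on the electron-rich phenoxide, to give 5-allyl-1-bromo-2-[5-allyl-3-methoxy-2-(methoxymethoxy)phenoxy]-3-methoxybenzene F5.
- F5 would undergo bromine–lithium exchange (n-BuLi, THF, −78 °C), borylation with B(OMe)3 and oxidation with H2O2/NaOH to deliver 7.

Bromination (step 1): the most likely failure is loss of site selectivity, either by bromonium formation at the allyl double bond or by a second ring bromination para to the methoxy group. The fallback protects the alkene as its dibromide during ring bromination. It sets out from 1, which would be treated with Br2 (2 equiv, CH2Cl2, 0 °C) to give 2-bromo-4-(2,3-dibromopropyl)-6-methoxyphenol F6 (racemic). Zinc dust in ethanol–acetic acid would then regenerate the double bond by reductive elimination of the vicinal dibromide and leave the aryl bromide untouched, so the route is rejoined at 2.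

Vinylation (step 8): the most likely failures are migration of allyl double bonds into conjugation through adventitious palladium hydride and homocoupling of the electron-rich benzylic bromide. The fallback avoids palladium and uses a cuprate-type substitution. It sets out from 11, which would be treated with CH2=CHMgBr and catalytic CuI in THF at −30 → 0 °C, and it comes back at 12. No new compound is made on the way.

## Further compounds

F1 | step 5 | 4-bromo-3-methoxybenzaldehyde | O=Cc1ccc(Br)c(OC)c1
F2 | step 3 | [5-allyl-3-methoxy-2-(methoxymethoxy)phenyl]boronic acid | C=CCc1cc(B(O)O)c(OCOC)c(OC)c1
F3 | step 4 | 4-allyl-2-iodo-6-methoxyphenol | C=CCc1cc(I)c(O)c(OC)c1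
F4 | step 4 | 5-allyl-1-iodo-3-methoxy-2-(methoxymethoxy)benzene | C=CCc1cc(I)c(OCOC)c(OC)c1
F5 | step 4 | 5-allyl-1-bromo-2-[5-allyl-3-methoxy-2-(methoxymethoxy)phenoxy]-3-methoxybenzene | C=CCc1cc(Br)c(Oc2cc(CC=C)cc(OC)c2OCOC)c(OC)c1
F6 | step 1 | 2-bromo-4-(2,3-dibromopropyl)-6-methoxyphenol (racemic) | BrCC(Br)Cc1cc(Br)c(O)c(OC)c1
F0 | step 8 | none | none
A1 | alternative 1 | 4-chloro-2-[5-allyl-3-methoxy-2-(methoxymethoxy)phenoxy]-3-methoxycyclobut-2-en-1-one (racemic) | COC1=C(Oc2cc(CC=C)cc(OC)c2OCOC)C(=O)C1Cl
A2 | alternative 1 | tributyl(penta-1,4-dien-2-yl)stannane | C=CCC(=C)[Sn](CCCC)(CCCC)CCCC
A3 | alternative 1 | 5-allyl-2-[5-allyl-3-methoxy-2-(methoxymethoxy)phenoxy]-3-methoxyphenol (identical with 7) | C=CCc1cc(O)c(Oc2cc(CC=C)cc(OC)c2OCOC)c(OC)c1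
A4 | alternative 1 | 5-allyl-3-methoxy-2-(methoxymethoxy)phenol | C=CCc1cc(O)c(OCOC)c(OC)c1
A5 | alternative 1 | dimethyl squarate (3,4-dimethoxycyclobut-3-ene-1,2-dione) | COC1=C(OC)C(=O)C1=O
A6 | alternative 2 | 2-(allyloxy)-1-(4-allyl-2-methoxyphenoxy)-3-methoxybenzene | C=CCOc1c(OC)cccc1Oc1ccc(CC=C)cc1OC
A7 | alternative 2 | 4-allyl-2-(4-allyl-2-methoxyphenoxy)-6-methoxyphenol | C=CCc1ccc(Oc2cc(CC=C)cc(OC)c2O)c(OC)c1
A8 | alternative 3 | 5-allyl-2-diazocyclohexane-1,3-dione | C=CCC1CC(=O)C(=[N+]=[N-])C(=O)C1
A9 | alternative 3 | 5-allyl-3-hydroxy-2-[5-allyl-3-methoxy-2-(methoxymethoxy)phenoxy]cyclohex-2-en-1-one (racemic) | C=CCC1CC(=O)C(Oc2cc(CC=C)cc(OC)c2OCOC)=C(O)C1
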